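**Retrosynthetic overview**

1. The ring A oxygens come last: C5–OH and C3–O by two allylic oxidations of the 4(15)-alkene, and the angelate by Mitsunobu inversion at C3.
2. The axial 8β-acetate comes from a C8 ketone (hydride from the face away from the angular methyl, acetylation in the same flask).
3. The decalin (rings A and B) is formed second, by proton-triggered transannular C5–C10 closure of a (7R)-8-oxogermacra-1(10),4,11(13)-trienoate; C7 relays to C10 and C5.
4. The ten-membered ring is formed first, at C6–C7: a π-allylpalladium cation from an allylic acetate is attacked by C7 of a silyl-masked dienolate, silicon leaving from C13 where the biosynthesis loses a proton; a chiral ligand sets C7.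
5. The acyclic C15 chain comes from (E,E)-8-chlorogeranyl acetate, CO and a β-stannyl α-(silylmethyl)acrylate, i.e. from geranyl acetate and methyl propiolate.

Assumption: the (R,R) ligand is taken to give the 7R macrocycle; if the first run shows the opposite sense, the (S,S) ligand is used and nothing else changes.

**Route**

Step 1
Reactants: 1 geranyl acetate
Product: 2 (2E,6E)-8-hydroxy-3,7-dimethylocta-2,6-dien-1-yl acetate
Conditions: SeO2 (0.1 equiv), t-BuOOH (3 equiv), salicylic acid (0.1 equiv), CH2Cl2, 0 °C to rt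
Reagents that add atoms: tert-butyl hydroperoxide, CC(C)(C)OO
Why: Catalytic Riley allylic oxidation (ene reaction then [2,3]-shift) attacks the E-methyl of the terminal, more electron-rich alkene because the allylic acetate deactivates the other one; both E geometries are kept and no stereocentre is formed.

Step 2
Reactants: 2 (2E,6E)-8-hydroxy-3,7-dimethylocta-2,6-dien-1-yl acetate
Product: 3 (2E,6E)-8-chloro-3,7-dimethylocta-2,6-dien-1-yl acetate
Conditions: NCS, Me2S, CH2Cl2, −20 to 0 °C
Reagents that add atoms: N-chlorosuccinimide, O=C1CCC(=O)N1Cl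
Why: Corey–Kim chlorination: the alkoxysulfonium salt is displaced by chloride in an SN2 step without allylic transposition, so the E alkene is untouched; the acetate survives and no stereocentre is formed.

Step 3
Reactants: 4 methyl propiolate
Product: 6 methyl (2Z)-3-(tributylstannyl)-2-[(trimethylsilyl)methyl]prop-2-enoate, via methyl 2-cuprio-3-(tributylstannyl)acrylate 5 (not isolated)
Conditions: Bu3SnH, lithium diisopropylamide, THF, −40 °C; CuBr·SMe2, −78 °C; add 4, −78 °C; then Me3SiCH2OTf, DMPU, −78 to −30 °C
Reagents that add atoms: tributyltin hydride, CCCC[SnH](CCCC)CCCC; (trimethylsilyl)methyl trifluoromethanesulfonate, C[Si](C)(C)COS(=O)(=O)C(F)(F)F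
Why: syn-Stannylcupration of the alkynoate (tin to the β-carbon) followed by C-alkylation of the vinylcopper with retention places tin cis to the new CH2SiMe3 group (2Z); no stereocentre is formed.

Step 4
Reactants: 3 (2E,6E)-8-chloro-3,7-dimethylocta-2,6-dien-1-yl acetate; 6 methyl (2Z)-3-(tributylstannyl)-2-[(trimethylsilyl)methyl]prop-2-enoate
Product: 7 methyl (2Z,6E,10E)-12-acetoxy-6,10-dimethyl-4-oxo-2-[(trimethylsilyl)methyl]dodeca-2,6,10-trienoate
Conditions: Pd2(dba)3·CHCl3 (2.5 mol%), AsPh3 (10 mol%), CO (3 atm), THF, 45 °C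
Reagents that add atoms: carbon monoxide, [C-]#[O+]
Why: Stille carbonylative cross-coupling: zerovalent palladium adds to the allylic chloride, CO inserts at the unsubstituted allyl terminus (6E kept) and the vinyl group transfers from tin with retention; the weak AsPh3 ligand under CO leaves the allylic acetate and the allylsilane untouched, and no stereocentre is formed.

Step 5
Reactants: 7 methyl (2Z,6E,10E)-12-acetoxy-6,10-dimethyl-4-oxo-2-[(trimethylsilyl)methyl]dodeca-2,6,10-trienoate
Product: 9 methyl (5S,7R,10R)-8-oxoeudesma-4(15),11(13)-dien-12-oate, via methyl (7R)-8-oxogermacra-1(10),4,11(13)-trien-12-oate 8 (not isolated)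
Conditions: Pd2(dba)3·CHCl3 (5 mol%), (R,R)-DACH-phenyl Trost ligand (12 mol%), Bu4N[Ph3SiF2] (1.1 equiv), PhMe, 0.003 M, syringe-pump addition of 7, 0 °C; cold SiO2 filtration; then 2,6-di-tert-butylpyridinium triflimide (20 mol%), CH2Cl2/(CF3)2CHOH 4:1, −40 to 0 °C
Reagents that add atoms: none
Why: Proposed new method: zerovalent palladium ionises the allylic acetate to a syn π-allyl cation (the laboratory counterpart of farnesyl diphosphate ionisation) and fluoride removes the silyl group, so the C11=C7 π bond attacks C6 through C7 and the C11=C13 methylene appears as in the biosynthetic 1,10-closure, with silicon leaving in place of the C13 proton; only the C7-centred dienolate can form because no amine or alkoxide base is present to enolise C9, attack at the unsubstituted allyl terminus keeps the 4E alkene, and the chiral ligand pocket selects the dienolate face to set C7 as R; the closest known reactions are the Tsuji–Trost asymmetric allylation of fluoride-unmasked silyl enol ethers, acetate-triggered desilylation in trimethylenemethane chemistry and π-allylpalladium macrocyclisation; the second stage is the classical acid-triggered germacrane-to-eudesmane transannular cation–olefin cyclisation, in which protonation at C1 and chair–chair closure of C5 onto C10 with the C7 side chain equatorial fix 10β-CH3 and 5α-H relative to C7, and the hindered pyridine removes the exposed C15 proton to give the 4(15)-alkene under conditions too mild to enolise the ketone.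

Step 6
Reactants: 9 methyl (5S,7R,10R)-8-oxoeudesma-4(15),11(13)-dien-12-oate
Product: 11 methyl (5S,7R,8R,10R)-8β-acetoxyeudesma-4(15),11(13)-dien-12-oate, via lithium tri-tert-butoxy(eudesm-8β-yloxy)aluminate 10 (not isolated)
Conditions: LiAlH(OtBu)3, THF, −78 to −30 °C; then Ac2O, DMAP, pyridine, −30 °C to rt
Reagents that add atoms: acetic anhydride, CC(=O)OC(C)=O
Why: Reductive acetylation: the bulky hydride reduces only the ketone and enters equatorially from the α-face because the axial β-approach is blocked by the syn-axial 10β-methyl, giving the axial 8β-alkoxide (8R, cis to the equatorial C7 side chain), which is acetylated in the flask before it can lactonise onto the ester.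

Step 7
Reactants: 11 methyl (5S,7R,8R,10R)-8β-acetoxyeudesma-4(15),11(13)-dien-12-oate
Product: 12 methyl (3R,5R,7R,8R,10R)-8β-acetoxy-3α-hydroxyeudesma-4(15),11(13)-dien-12-oate
Conditions: SeO2 (0.3 equiv), t-BuOOH (3 equiv), CH2Cl2, rt
Reagents that add atoms: tert-butyl hydroperoxide, CC(C)(C)OO
Why: Riley oxidation: the ene step at C15 removes the axial H-3α (a CH2 reacts faster than the tertiary C5–H) and the [2,3]-shift restores the 4(15)-alkene while delivering oxygen axially, giving the 3α-alcohol; the electron-poor acrylate is inert.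

Step 8
Reactants: 12 methyl (3R,5R,7R,8R,10R)-8β-acetoxy-3α-hydroxyeudesma-4(15),11(13)-dien-12-oate; 13 angelic acid
Product: 14 methyl (3S,5R,7R,8R,10R)-8β-acetoxy-3β-angeloyloxyeudesma-4(15),11(13)-dien-12-oate
Conditions: PPh3, DIAD, PhMe, 0 °C to rt
Reagents that add atoms: none
Why: Mitsunobu esterification: SN2 displacement of the axial oxyphosphonium group by the carboxylate inverts C3 to the equatorial 3β-ester, and because the acid reacts as a carboxylate rather than an activated acyl species the Z (angelate) geometry is not scrambled.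

Step 9
Reactants: 14 methyl (3S,5R,7R,8R,10R)-8β-acetoxy-3β-angeloyloxyeudesma-4(15),11(13)-dien-12-oate
Product: 15 methyl (3S,5S,7R,8R,10R)-8β-acetoxy-3β-angeloyloxy-5α-hydroxyeudesma-4(15),11(13)-dien-12-oate
Conditions: SeO2 (0.5 equiv), t-BuOOH (3 equiv), salicylic acid (0.1 equiv), ClCH2CH2Cl, 40 °C
Reagents that add atoms: tert-butyl hydroperoxide, CC(C)(C)OO
Why: Riley oxidation: with C3–H deactivated by its geminal acyloxy group, the ene step removes the axial tertiary H-5α and the [2,3]-shift returns the 4(15)-alkene while placing oxygen on the α-face of C5, anti to the 10β-methyl, so the trans-decalin and the 5S configuration result.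

**Compound list**

1 | geranyl acetate, (2E)-3,7-dimethylocta-2,6-dien-1-yl acetate | CC(C)=CCC/C(C)=C/COC(C)=O | starting material
2 | (2E,6E)-8-hydroxy-3,7-dimethylocta-2,6-dien-1-yl acetate | OC/C(C)=C/CC/C(C)=C/COC(C)=O | intermediate
3 | (2E,6E)-8-chloro-3,7-dimethylocta-2,6-dien-1-yl acetate | ClC/C(C)=C/CC/C(C)=C/COC(C)=O | intermediate
4 | methyl propiolate (methyl prop-2-ynoate) | C#CC(=O)OC | starting material
5 | methyl (2Z)-2-cuprio-3-(tributylstannyl)prop-2-enoate (tin cis to copper) | COC(=O)/C([Cu])=C/[Sn](CCCC)(CCCC)CCCC | intermediate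
6 | methyl (2Z)-3-(tributylstannyl)-2-[(trimethylsilyl)methyl]prop-2-enoate | COC(=O)/C(C[Si](C)(C)C)=C/[Sn](CCCC)(CCCC)CCCC | intermediate
7 | methyl (2Z,6E,10E)-12-acetoxy-6,10-dimethyl-4-oxo-2-[(trimethylsilyl)methyl]dodeca-2,6,10-trienoate | COC(=O)/C(C[Si](C)(C)C)=C/C(=O)C/C(C)=C/CC/C(C)=C/COC(C)=O | intermediate
8 | methyl 2-[(1R,3E,7E)-4,8-dimethyl-10-oxocyclodeca-3,7-dien-1-yl]prop-2-enoate, i.e. methyl (7R)-8-oxogermacra-1(10)E,4E,11(13)-trien-12-oate | C=C(C(=O)OC)[C@H]1C/C=C(\C)CC/C=C(\C)CC1=O | intermediate
9 | methyl (5S,7R,10R)-8-oxoeudesma-4(15),11(13)-dien-12-oate (5α-H, 10β-CH3, 7β side chain) | C=C(C(=O)OC)[C@H]1C[C@H]2C(=C)CCC[C@]2(C)CC1=O | intermediate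
10 | lithium tri-tert-butoxy{[(5S,7R,8R,10R)-12-methoxy-12-oxoeudesma-4(15),11(13)-dien-8-yl]oxy}aluminate (8β-O–Al) | C=C(C(=O)OC)[C@H]1C[C@H]2C(=C)CCC[C@]2(C)C[C@H]1O[Al-](OC(C)(C)C)(OC(C)(C)C)OC(C)(C)C.[Li+] | intermediate
11 | methyl (5S,7R,8R,10R)-8β-acetoxyeudesma-4(15),11(13)-dien-12-oate | C=C(C(=O)OC)[C@H]1C[C@H]2C(=C)CCC[C@]2(C)C[C@H]1OC(C)=O | intermediate
12 | methyl (3R,5R,7R,8R,10R)-8β-acetoxy-3α-hydroxyeudesma-4(15),11(13)-dien-12-oate | C=C(C(=O)OC)[C@H]1C[C@H]2C(=C)[C@H](O)CC[C@]2(C)C[C@H]1OC(C)=O | intermediate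
13 | angelic acid, (2Z)-2-methylbut-2-enoic acid | C/C=C(/C)C(=O)O | starting material
14 | methyl (3S,5R,7R,8R,10R)-8β-acetoxy-3β-angeloyloxyeudesma-4(15),11(13)-dien-12-oate | C=C(C(=O)OC)[C@H]1C[C@H]2C(=C)[C@@H](OC(=O)/C(C)=C\C)CC[C@]2(C)C[C@H]1OC(C)=O | intermediate
15 | methyl (3S,5S,7R,8R,10R)-8β-acetoxy-3β-angeloyloxy-5α-hydroxyeudesma-4(15),11(13)-dien-12-oate | C=C(C(=O)OC)[C@H]1C[C@@]2(O)C(=C)[C@@H](OC(=O)/C(C)=C\C)CC[C@]2(C)C[C@H]1OC(C)=O | target

**Step count and risks**

Total: 9 steps. Longest linear sequence: 8 steps (steps 1, 2, 4, 5, 6, 7, 8, 9 from geranyl acetate); step 3 makes the coupling partner 6 from methyl propiolate.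

Step 5 is the most likely to fail. The ten-membered ring may lose to the twelve-membered γ-alkylation product or to oligomers, the C7 centre of 8 is acidic so its ee can erode before the acid stage, and proton loss after the cyclisation may give the 3-ene beside the 4(15)-ene. The fallback sets out from 7 and comes back at 11. Ring closure with achiral Pd(PPh3)4 and Bu4N[Ph3SiF2] gives the racemic macrocycle methyl 2-[(3E,7E)-4,8-dimethyl-10-oxocyclodeca-3,7-dien-1-yl]prop-2-enoate F1, and a reduction then fixes the stereochemistry instead of the C–C bond formation. Because C7–H of F1 lies between the ketone and the vinyl group, it epimerises during transfer hydrogenation with RuCl(p-cymene)[TsDPEN] (whichever enantiomer leads to the 7R,8R series) in HCO2H/Et3N, so a dynamic kinetic resolution gives the cis alcohol methyl (7R,8R)-8-hydroxygermacra-1(10)E,4E,11(13)-trien-12-oate F2. Ac2O/DMAP gives methyl (7R,8R)-8-acetoxygermacra-1(10)E,4E,11(13)-trien-12-oate F3, and the buffered acid of step 5 closes the decalin to 11.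

Step 9 is next: a tertiary allylic C–H is oxidised slowly, and oxidation at C3–H with loss of the angelate or over-oxidation may win. The fallback sets out from 11 and comes back at 15, building the C5 hydroxyl from an epoxide before C3 is touched. TsOH (cat., PhH, 50 °C) moves the alkene into the ring to give methyl 8β-acetoxyeudesma-4,11(13)-dien-12-oate F4. mCPBA adds anti to the 10β-methyl to give methyl 8β-acetoxy-4α,5α-epoxyeudesm-11(13)-en-12-oate F5. Cp2TiCl2/Mn (Cp2TiCl, trivalent titanium) opens the epoxide to the C4 radical, and loss of a C15 hydrogen gives methyl 8β-acetoxy-5α-hydroxyeudesma-4(15),11(13)-dien-12-oate F6. SeO2/t-BuOOH can now only attack C3 and gives methyl 8β-acetoxy-3α,5α-dihydroxyeudesma-4(15),11(13)-dien-12-oate F7, whose secondary hydroxyl alone undergoes Mitsunobu inversion with 13 (PPh3, DIAD) to give 15.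

Step 3 is the third: alkylation of the vinylcopper 5 with the silylmethyl triflate may be slow and lose the alkene geometry. The fallback sets out from 4 (and uses 3) and comes back at 7, building the silylmethyl group onto an ynone instead. Methyl propiolate is stannylated with Bu3SnOMe (neat, rt) to methyl 3-(tributylstannyl)prop-2-ynoate F8. Carbonylative Stille coupling of F8 with 3 under the conditions of step 4 gives methyl (6E,10E)-12-acetoxy-6,10-dimethyl-4-oxododeca-6,10-dien-2-ynoate F9. Conjugate addition of (Me3SiCH2)2CuLi (THF, −78 °C, β to the ketone), with equilibration through the allenolate before the quench, gives 7.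

**Further compounds**

F1 | step 5 | methyl 2-[(3E,7E)-4,8-dimethyl-10-oxocyclodeca-3,7-dien-1-yl]prop-2-enoate (racemic) | C=C(C(=O)OC)C1C/C=C(\C)CC/C=C(\C)CC1=O
F2 | step 5 | methyl (7R,8R)-8-hydroxygermacra-1(10)E,4E,11(13)-trien-12-oate | C=C(C(=O)OC)[C@H]1C/C=C(\C)CC/C=C(\C)C[C@H]1O
F3 | step 5 | methyl (7R,8R)-8-acetoxygermacra-1(10)E,4E,11(13)-trien-12-oate | C=C(C(=O)OC)[C@H]1C/C=C(\C)CC/C=C(\C)C[C@H]1OC(C)=O
F4 | step 9 | methyl 8β-acetoxyeudesma-4,11(13)-dien-12-oate | C=C(C(=O)OC)[C@H]1CC2=C(C)CCC[C@]2(C)C[C@H]1OC(C)=O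
F5 | step 9 | methyl 8β-acetoxy-4α,5α-epoxyeudesm-11(13)-en-12-oate | C=C(C(=O)OC)[C@H]1C[C@@]2(O3)[C@@]3(C)CCC[C@]2(C)C[C@H]1OC(C)=O
F6 | step 9 | methyl 8β-acetoxy-5α-hydroxyeudesma-4(15),11(13)-dien-12-oate | C=C(C(=O)OC)[C@H]1C[C@@]2(O)C(=C)CCC[C@]2(C)C[C@H]1OC(C)=O
F7 | step 9 | methyl 8β-acetoxy-3α,5α-dihydroxyeudesma-4(15),11(13)-dien-12-oate | C=C(C(=O)OC)[C@H]1C[C@@]2(O)C(=C)[C@H](O)CC[C@]2(C)C[C@H]1OC(C)=O
F8 | step 3 | methyl 3-(tributylstannyl)prop-2-ynoate | COC(=O)C#C[Sn](CCCC)(CCCC)CCCC
F9 | step 3 | methyl (6E,10E)-12-acetoxy-6,10-dimethyl-4-oxododeca-6,10-dien-2-ynoate | COC(=O)C#CC(=O)C/C(C)=C/CC/C(C)=C/COC(C)=O
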